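Remark on conventions: carbons are numbered as in the elemane skeleton of the target (ring C5–C10; C1=C2 vinyl and C14 methyl on C10; C3=C4–C15 on C5; C11–C13 on C7). β is the ring face of the C10 methyl group. In 2–5 the carbonyl carbon is the future C9 and the silyloxy carbon the future C6. The acetal carbon C12 made in step 14 is carried as both epimers, which converge at the lactone.

## Structural features

The target is a cyclohexane (C5–C10) in which all six ring carbons are stereogenic, cis-fused across C7–C8 to a γ-lactone (O8–C12(=O)–C11–C7). The lactone α-carbon C11 is a seventh stereocentre, with its methyl on the convex face, cis to H7. C10 is quaternary (methyl β, vinyl α) and lies between C9 (free hydroxyl, α) and C5 (2-substituted acrolein, β); C6 carries the isobutyrate (β). O9 is trans to O8, whereas O8, the C7–C11 bond, O6, the C5 arm and the C10 methyl all lie on the β face, so O6, O8 and the C10 methyl are mutually 1,3-syn. The fragile groups are the α-substituted acrolein (next to a C5 that becomes epimerisable once C6 is a ketone), a lactone that could translactonise onto a free cis 6-hydroxyl, and two terminal alkenes that rule out hydrogenation and unselective electrophilic oxidants. The real difficulty is the contiguous stereo-array around a quaternary carbon and the crowded β face: a 6β-hydroxyl, syn-axial to the C10 methyl and O8, would be hard to acylate late. The key step exploits the cis relationship of O8, the C7–C11 bond and O6. A C11 radical held on O8 through an acetal can reach C7 of a C6=C7 enol derivative only from the β face, which closes the oxolane (the lactone at acetal level) cis-fused and leaves C6 to be set by hydrogen transfer from the open α face.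

## Logic of the disconnections

The last two operations are functional. The C9–O–benzyl bond of 31 is broken to give 32, and the C15 oxygen of 31 is taken back to the methyl of an isopropenyl group in 29. The enal and the free hydroxyl are the most reactive groups, so they appear last. The gain is that C3/C4/C15 travel as an inert 1,1-disubstituted alkene, which tolerates the aqueous acid needed for the lactone and is installed by one cuprate addition. The forward oxidation must take the allylic methyl and leave the C5 methine and the vinyl group alone.

The C11–C13 bond is cut next, 29 ⇒ 27. A methyl on the convex face of a cis-fused lactone is what enolate alkylation delivers, and removing it makes the radical needed earlier a primary one. The forward step must enolise the lactone without touching the isobutyrate.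

C12 is taken from the lactone to the acetal level, 27 ⇒ 25 (through 26). An acetal tether cyclises as a radical where an ester tether does not. The forward step needs a hydrolysis–oxidation mild enough for the benzyl-type ether, the ester and two alkenes.

The strategic cut is C7–C11, 25 ⇒ 24. It opens the oxolane and removes the stereocentres C7 and C6 together, leaving a cyclohexene with only C5, C8, C9 and C10 stereogenic. The forward step needs a C11 radical held on O8, an acceptor alkene C6=C7 that already carries the C6 oxygen, cis ring fusion, and hydrogen delivery to C6 from the α face. The C6 oxygen is acylated as the isobutyrate at the enol stage, so the crowded 6β-position is never esterified later and never faces the lactone as a free hydroxyl.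

The O6–acyl bond and then the O8–C12 bond are cut, 24 ⇒ 22 ⇒ 21 + 6. This reduces the radical precursor to a β-hydroxy ketone and a two-carbon enol ether. The forward steps demand enolisation toward C7 and O-acylation without β-elimination of the C8 oxygen.

The C8–O bond is cut, 21 ⇒ 19; the β-hydroxy ketone is the formal hydrate of an enone. O8 is thereby introduced late and trans to O9 under the direction of the C9 ether, so the two oxygens never have to be told apart. The forward step must add to the β face of C8.

No skeletal bond is cut between 19 and 13; the enone is traced back through 17, 16, 15 and 14. The C6 carbinol of 13, having served as control element, becomes the ketone, and the C9 ketone becomes the protected axial alcohol. The demands are equatorial hydride delivery at C9 and dehydrogenation of 17 toward C7–C8 only.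

The C10–C1 and C5–C4 bonds are cut, 13 ⇒ 12 ⇒ 5 + 9 + 8. Both bonds are made in one flask on an enone with a single stereocentre. The vinyl group is reached from a selenium-bearing aldol adduct because a direct vinyl electrophile is not available. The forward step must add anti to the C6 silyloxy group and trap the enolate trans to the new C5 substituent.

8 is taken back to 6 by cutting its C–Se bond.

Finally the C10–C14 bond is cut, 5 ⇒ 4 ⇒ 3, and the alkene and stereocentre of 3 are traced through 2 to the achiral 1. The single demand is discrimination between the two enantiotopic α-methylene groups of 1; every later stereocentre is relayed from this one.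

## Other disconnections considered

Alternative 1: The cut is the ring bond C5–C6, with O6 tied temporarily to C15 as a lactone. In the forward sense the open-chain aldehyde A2 carries on C10 the methyl, the vinyl and a (Z)-2-(bromomethyl)enoate arm. Activated zinc (zerovalent zinc) turns the bromide into an allylzinc, which adds through its γ-carbon C5 to the C6 aldehyde and closes the carbocycle; the zinc alkoxide then closes onto the ester to give the relay α-methylene lactone A1.
- In favour: one operation forms the ring, sets C5 and C6 cis through a cyclic transition state, and installs C3, C4 and C15 with the exocyclic methylene in place. No late allylic oxidation is needed, and on this point the alternative is the better plan. It is tin-free and the reaction type is dependable.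
- Against: A2 needs five stereocentres (C7–C11), one quaternary, built by open-chain control, and its aldehyde is α to an epimerisable C7. After ring closure the relay lactone of A1 must be opened, C15 reduced from the acid to the aldehyde level, O6 acylated as a hindered alcohol, and the second lactone closed on O8.
- Comparison: structurally the alternative handles the acrolein and C5–C6 more directly; the chosen plan handles the C6–C7–C8 lactone region more directly and keeps every stereocentre under ring control. Mechanistically a polar organozinc addition is the equal of the radical chain in reliability and better in work-up. In step economy the gain at the acrolein would probably be spent on A2 and on the lactone relay.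

Alternative 2: The cut is the C8=C9 double bond of a cyclohexene, C10 being a methyl-divinyl carbon before ring closure. Forward, triene A4 meets a chiral molybdenum imido alkylidene, Mo(N-2,6-i-Pr2C6H3)(CHCMe2Ph)(3,3'-di-tert-butyl-5,5',6,6'-tetramethylbiphenyl-2,2'-diolate) (hexavalent molybdenum). Metathesis of the C8 vinyl group with one of the two C10 vinyl groups gives cyclohexene A3 and ethylene, and the other vinyl group stays as that of the target.
- In favour: the quaternary centre is created catalytically by group selection, with no vinyl-cation equivalent, and the C6 isobutyrate is present from the outset. The C8=C9 alkene of A3 is placed so that α-epoxidation and opening at C8 by the C12 carboxyl would give the trans O8/O9 pattern and the cis lactone in two operations. In steps after ring closure the alternative is the equal or the better.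
- Against: the two vinyl groups are diastereotopic because C5, C6 and C7 are already stereogenic, so the catalyst must match or override substrate bias. Ring closure next to a quaternary carbon is slow for an air-sensitive catalyst exposed to Lewis-basic oxygens. The epoxidation must choose the ring alkene over the vinyl group and the α face. A4 and the unveiling of the acrolein from its diol acetonide both cost steps.
- Comparison: the chosen plan sets C10 by substrate control in a ring, which is less elegant but does not depend on a matched catalyst. The metathesis is catalytic and avoids tin, a point on which it is better. Overall step counts should be similar.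

Alternative 3: The cuts are C10–C14 and C5–C4, made together by a [2+2] photocycloaddition. Forward, enone A6 and propargyl silyl ether A7 are irradiated near 350 nm, and the excited enone adds the alkyne across C5=C10 to give the cis-fused cyclobutene A5.
- In favour: two bonds on the most congested pair of ring carbons from two simple partners, an enforced cis fusion, and approach anti to the C9 silyloxy group, which should place C14 on the β face. In bond-forming economy for the C5/C10 pair it is the equal or the better of steps 6 and 7 here.
- Against: head-to-head versus head-to-tail regiochemistry is often poorly controlled, and cyclobutene adducts undergo secondary photoreactions. The C14=C4 bond of A5 must then be cleaved, C14 reduced from the aldehyde to the methyl level, the C4 ketone methylenated while C5 sits between two carbonyl groups, and the oxyethyl arm turned into the vinyl group. C7 and C8 remain untouched.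
- Comparison: this route addresses a different part of the problem and would still need a lactone annulation of the kind chosen here. Its excited-state mechanism is less predictable in regiochemistry than ground-state cuprate chemistry, and it is longer in redox adjustments.

Key step: step 16

## Route

Step 1
Reactants: 1 4-(tert-butyldimethylsilyloxy)cyclohexanone
Product: 2 (S)-4-(tert-butyldimethylsilyloxy)-1-(trimethylsilyloxy)cyclohexene
Conditions: (R,R)-bis(1-phenylethyl)amine, n-BuLi, LiCl, TMSCl (internal quench), THF, −78 °C
Reagents that add atoms: chlorotrimethylsilane C[Si](C)(C)Cl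
Why: Enantioselective deprotonation of a 4-substituted cyclohexanone by a chiral lithium amide with internal silyl quench; the base selects one of the two enantiotopic axial α-hydrogens, which makes the silyloxy carbon (future C6) the only stereocentre. The sense of induction is assumed from other 4-substituted cyclohexanones (the enantiomeric amide would be used if it proved opposite), and enantiomeric purity is to be checked at 3.

Step 2
Reactants: 2 (S)-4-(tert-butyldimethylsilyloxy)-1-(trimethylsilyloxy)cyclohexene
Product: 3 (S)-4-(tert-butyldimethylsilyloxy)cyclohex-2-enone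
Conditions: Pd(OAc)2, MeCN, rt
Reagents that add atoms: none
Why: Ito–Saegusa oxidation: the silyl enol ether gives a palladium enolate that loses β-hydride toward C3, so the enone forms on the side fixed in step 1 and the stereocentre is untouched.

Step 3
Reactants: 3 (S)-4-(tert-butyldimethylsilyloxy)cyclohex-2-enone
Product: 4 (S)-4-(tert-butyldimethylsilyloxy)-2-iodocyclohex-2-enone
Conditions: I2, pyridine, CH2Cl2, rt
Reagents that add atoms: iodine II
Why: α-Iodination of an enone by conjugate addition of pyridine, iodination of the enolate and elimination; the γ-stereocentre is not involved.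

Step 4
Reactants: 4 (S)-4-(tert-butyldimethylsilyloxy)-2-iodocyclohex-2-enone
Product: 5 (S)-4-(tert-butyldimethylsilyloxy)-2-methylcyclohex-2-enone
Conditions: Me2Zn, Pd(dppf)Cl2 (cat.), THF, rt
Reagents that add atoms: dimethylzinc C[Zn]C
Why: Negishi coupling of an α-iodoenone; the neutral conditions avoid base-induced loss of the γ-silyloxy group, and the methyl introduced is the future C14.

Step 5
Reactants: 6 ethyl vinyl ether
Product: 8 (phenylselanyl)acetaldehyde, via 1-chloro-1-ethoxy-2-(phenylselanyl)ethane 7 (not isolated)
Conditions: PhSeCl, CH2Cl2, −78 °C; then H2O, NaHCO3, rt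
Reagents that add atoms: benzeneselenenyl chloride Cl[Se]c1ccccc1; water O
Why: Electrophilic selenenylation of the enol ether places selenium on the terminal carbon and chloride on the oxygen-bearing carbon; hydrolysis of the α-chloro ether gives the aldehyde, which is used fresh as a vinyl cation equivalent.

Step 6
Reactants: 5 (S)-4-(tert-butyldimethylsilyloxy)-2-methylcyclohex-2-enone; 9 isopropenylmagnesium bromide; 8 (phenylselanyl)acetaldehyde
Product: 12 10α-[1-hydroxy-2-(phenylselanyl)ethyl]-5β-isopropenyl-10β-methyl-6α-(TBS-oxy)cyclohexan-9-one (carbinol epimers), via bromomagnesium enolate 10 (not isolated), via chlorozinc enolate 11 (not isolated)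
Conditions: CuBr·SMe2 (cat.), THF, −40 °C; ZnCl2, −78 °C; then 8, −78 °C; aq NH4Cl
Reagents that add atoms: none
Why: Copper-catalysed conjugate addition of the alkenyl Grignard reagent anti to the C6 silyloxy group sets C5 (β); the zinc enolate then adds to 8 trans-diaxially to the new C5 substituent, which creates the quaternary C10 with the methyl β and the two-carbon arm α (three-component conjugate addition–aldol coupling). The carbinol carbon is uncontrolled and is removed in step 7.

Step 7
Reactants: 12 10α-[1-hydroxy-2-(phenylselanyl)ethyl]-5β-isopropenyl-10β-methyl-6α-(TBS-oxy)cyclohexan-9-one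
Product: 13 5β-isopropenyl-10β-methyl-6α-(TBS-oxy)-10α-vinylcyclohexan-9-one
Conditions: MsCl, Et3N, CH2Cl2, 0 °C → rt
Reagents that add atoms: none
Why: Mesylation of the β-hydroxy selenide triggers anti elimination through a seleniranium ion (reductive elimination of β-hydroxy selenides), which gives the vinyl group without touching the ketone or any stereocentre.

Step 8
Reactants: 13 5β-isopropenyl-10β-methyl-6α-(TBS-oxy)-10α-vinylcyclohexan-9-one
Product: 14 5β-isopropenyl-10β-methyl-6α-(TBS-oxy)-10α-vinylcyclohexan-9α-ol
Conditions: LiBH(s-Bu)3, THF, −78 °C; H2O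
Reagents that add atoms: none
Why: In the chair with the C10 methyl axial and all other groups equatorial, the bulky borohydride attacks the C9 ketone along the equatorial trajectory, as hindered hydrides do with ketones next to a quaternary carbon; this gives the axial 9α-alcohol, trans to the C10 methyl (diastereoselective ketone reduction).

Step 9
Reactants: 14 5β-isopropenyl-10β-methyl-6α-(TBS-oxy)-10α-vinylcyclohexan-9α-ol
Product: 15 5β-isopropenyl-9α-(4-methoxybenzyloxy)-10β-methyl-6α-(TBS-oxy)-10α-vinylcyclohexane
Conditions: NaH, PMBCl, Bu4NI (cat.), DMF, 0 °C → rt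
Reagents that add atoms: 4-methoxybenzyl chloride COc1ccc(CCl)cc1
Why: Williamson etherification; the PMB ether is orthogonal to the silyl ether removed next and is cleaved oxidatively at the very end.

Step 10
Reactants: 15 5β-isopropenyl-9α-(4-methoxybenzyloxy)-10β-methyl-6α-(TBS-oxy)-10α-vinylcyclohexane
Product: 16 5β-isopropenyl-9α-(4-methoxybenzyloxy)-10β-methyl-10α-vinylcyclohexan-6α-ol
Conditions: Bu4NF, THF, rt
Reagents that add atoms: none
Why: Fluoride cleavage of the silyl ether frees the C6 hydroxyl, whose stereochemical task ended in step 6.

Step 11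
Reactants: 16 5β-isopropenyl-9α-(4-methoxybenzyloxy)-10β-methyl-10α-vinylcyclohexan-6α-ol
Product: 17 5β-isopropenyl-9α-(4-methoxybenzyloxy)-10β-methyl-10α-vinylcyclohexan-6-one
Conditions: DMP, NaHCO3, CH2Cl2, rt
Reagents that add atoms: none
Why: Dess–Martin oxidation under buffered, near-neutral conditions, so that C5, now α to the ketone and allylic, neither epimerises nor lets the isopropenyl double bond move into conjugation.

Step 12
Reactants: 17 5β-isopropenyl-9α-(4-methoxybenzyloxy)-10β-methyl-10α-vinylcyclohexan-6-one
Product: 19 5β-isopropenyl-9α-(4-methoxybenzyloxy)-10β-methyl-10α-vinylcyclohex-7-en-6-one, via trimethylsilyl enol ether 18 (not isolated)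
Conditions: LiN(i-Pr)2, TMSCl (internal quench), THF, −78 °C; then Pd(OAc)2, MeCN, rt
Reagents that add atoms: none
Why: Kinetic deprotonation at C7 (the C5 hydrogen is tertiary and screened by C10) followed by Ito–Saegusa oxidation; dehydrogenation can only run toward C8 because C10 is quaternary, and no stereocentre is formed or lost.

Step 13
Reactants: 19 5β-isopropenyl-9α-(4-methoxybenzyloxy)-10β-methyl-10α-vinylcyclohex-7-en-6-one
Product: 21 8β-hydroxy-5β-isopropenyl-9α-(4-methoxybenzyloxy)-10β-methyl-10α-vinylcyclohexan-6-one, via β-boryl ketone 20 (not isolated)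
Conditions: CuCl (cat.), DPEphos (cat.), NaOt-Bu (cat.), B2pin2, MeOH, THF, rt; then NaBO3·4H2O, THF/H2O, rt
Reagents that add atoms: sodium perborate [Na+].[O-]B1OO1
Why: Copper-catalysed conjugate borylation and perborate oxidation with retention amount to a formal hydration of the enone; the boryl copper adds to C8 anti to the adjacent C9 ether, as cuprates do with 4-alkoxycyclohexenones, which gives the 8β-hydroxyl trans to O9.

Step 14
Reactants: 21 8β-hydroxy-5β-isopropenyl-9α-(4-methoxybenzyloxy)-10β-methyl-10α-vinylcyclohexan-6-one; 6 ethyl vinyl ether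
Product: 22 8β-(2-bromo-1-ethoxyethoxy)-5β-isopropenyl-9α-(4-methoxybenzyloxy)-10β-methyl-10α-vinylcyclohexan-6-one (acetal epimers)
Conditions: NBS, CH2Cl2, −40 → 0 °C
Reagents that add atoms: N-bromosuccinimide O=C1CCC(=O)N1Br
Why: Bromination of 6 gives a β-bromo oxocarbenium ion that the 8-hydroxyl captures (haloacetalisation); 6 is far more nucleophilic than the isopropenyl and vinyl groups, and the acetal epimers are of no consequence.

Step 15
Reactants: 22 8β-(2-bromo-1-ethoxyethoxy)-5β-isopropenyl-9α-(4-methoxybenzyloxy)-10β-methyl-10α-vinylcyclohexan-6-one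
Product: 24 8β-(2-bromo-1-ethoxyethoxy)-5β-isopropenyl-9α-(4-methoxybenzyloxy)-10β-methyl-10α-vinylcyclohex-6-en-6-yl isobutyrate, via lithium enolate 23 (not isolated)
Conditions: LiN(i-Pr)2, THF, −78 °C; then (i-PrCO)2O, −78 → −20 °C
Reagents that add atoms: isobutyric anhydride CC(C)C(=O)OC(=O)C(C)C
Why: Kinetic enolisation toward C7 and O-acylation of the lithium enolate by the anhydride give the C6=C7 enol ester (enol ester formation from a preformed enolate); low temperature and a short enolate lifetime are meant to suppress β-elimination of the C8 alkoxy group and attack of C7 on the bromide. The acyl group is the isobutyrate of the target, so C6 is never acylated as a hindered axial alcohol.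

Step 16
Reactants: 24 8β-(2-bromo-1-ethoxyethoxy)-5β-isopropenyl-9α-(4-methoxybenzyloxy)-10β-methyl-10α-vinylcyclohex-6-en-6-yl isobutyrate
Product: 25 cis-fused 2-ethoxyoxolane (O8–C12–C11–C7) with 6β-isobutyrate and 9α-PMB ether and 5β-isopropenyl and 10β-methyl-10α-vinyl groups (acetal epimers)
Conditions: Bu3SnH (slow addition), AIBN (cat.), benzene, 80 °C, high dilution
Reagents that add atoms: none
Why: The tributyltin radical abstracts bromine from 24 to give a primary radical at C11, which adds to C7 of the C6=C7 enol ester; the resulting α-acyloxy radical at C6 takes hydrogen from Bu3SnH and the chain continues (Ueno–Stork haloacetal cyclisation, whose closest known cases are haloacetals of cyclic allylic alcohols closing onto enol ethers and enol esters). The oxolane closes in the 5-exo-trig mode; 6-endo attack at C6 is disfavoured by the short O8 tether and by the substituent on C6. C7 is controlled by the tether: three atoms from the β-oxygen on C8 can reach only the β face, so the fusion is cis and H7 stays α. C6 is controlled by its surroundings: the radical is flanked by β-substituents on C5 and C7 and faces the syn-axial C10 methyl and O8 across the β face, so the stannane should approach from the α face and leave the acyloxy group β. The step needs cyclisation to outrun direct reduction of the C11 radical, which slow addition of the stannane at high dilution secures. It also needs both spectator alkenes to stay out: the vinyl group is reachable from C11 only through an eight-membered transition state, and from C6 only by reversible 3-exo or unfavourable 4-exo closure onto the isopropenyl or vinyl group. An enol ester is used instead of a silyl enol ether so that the C6 ester is in place after this step and no free 6-hydroxyl ever faces the lactone.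

Step 17
Reactants: 25 cis-fused 2-ethoxyoxolane with 6β-isobutyrate and 9α-PMB ether
Product: 27 8β,12-lactone (cis-fused γ-lactone, C11 unsubstituted) with 6β-isobutyrate and 9α-PMB ether, via lactol 26 (not isolated)
Conditions: 1 M HCl, THF, rt; then Pr4N[RuO4] (cat.), NMO, 4 Å molecular sieves, CH2Cl2, rt
Reagents that add atoms: water O
Why: Aqueous acid hydrolyses the 2-ethoxyoxolane to the lactol, and catalytic perruthenate oxidises the crude lactol to the γ-lactone (Ley–Griffith oxidation); both acetal epimers converge, and the PMB ether, the ester and the alkenes are inert to both stages.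

Step 18
Reactants: 27 8β,12-lactone with 6β-isobutyrate and 9α-PMB ether
Product: 29 11α-methyl-8β,12-lactone with 6β-isobutyrate and 9α-PMB ether, via lithium lactone enolate 28 (not isolated)
Conditions: LiN(SiMe3)2, THF, −78 °C; then MeI, −78 → −40 °C
Reagents that add atoms: iodomethane CI
Why: The silylamide removes a C11 hydrogen of the lactone, which is more acidic and far more accessible than the methine of the isobutyrate. Iodomethane then attacks the enolate from the convex face of the cis-fused bicycle, the face of H7 and H8, to give the 11α-methyl group (lactone enolate alkylation).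

Step 19
Reactants: 29 11α-methyl-8β,12-lactone with 6β-isobutyrate and 9α-PMB ether
Product: 31 9-O-PMB ether of the target (C15 aldehyde on the C4 methylene unit), via allylic alcohol 30 (not isolated)
Conditions: SeO2 (cat.), t-BuOOH, CH2Cl2, rt; then MnO2, CH2Cl2, rt
Reagents that add atoms: selenium dioxide O=[Se]=O (oxygen transferred to C15; reoxidised by tert-butyl hydroperoxide CC(C)(C)OO)
Why: Selenium dioxide oxidises the allylic methyl of the 1,1-disubstituted alkene by an ene reaction and 2,3-sigmatropic shift; the methyl reacts in preference to the hindered C5 methine, and the vinyl group has no allylic hydrogen. MnO2 then takes the allylic alcohol, and only it, to the aldehyde.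

Step 20
Reactants: 31 9-O-PMB ether of the target
Product: 32 CNP0198892.2
Conditions: DDQ, CH2Cl2/pH 7 buffer, 0 °C → rt
Reagents that add atoms: none
Why: DDQ oxidises the electron-rich benzyl ether to an oxocarbenium ion that water cleaves, which frees the 9α-hydroxyl under neutral conditions that the enal, the lactone, the ester and the vinyl group tolerate.

## Compound list

1 | 4-(tert-butyldimethylsilyloxy)cyclohexanone | O=C1CCC(O[Si](C)(C)C(C)(C)C)CC1 | starting material
2 | (S)-4-(tert-butyldimethylsilyloxy)-1-(trimethylsilyloxy)cyclohexene | C[Si](C)(C)OC1=CC[C@@H](O[Si](C)(C)C(C)(C)C)CC1 | intermediate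
3 | (S)-4-(tert-butyldimethylsilyloxy)cyclohex-2-enone | O=C1C=C[C@@H](O[Si](C)(C)C(C)(C)C)CC1 | intermediate
4 | (S)-4-(tert-butyldimethylsilyloxy)-2-iodocyclohex-2-enone | O=C1C(I)=C[C@@H](O[Si](C)(C)C(C)(C)C)CC1 | intermediate
5 | (S)-4-(tert-butyldimethylsilyloxy)-2-methylcyclohex-2-enone | CC1=C[C@@H](O[Si](C)(C)C(C)(C)C)CCC1=O | intermediate
6 | ethyl vinyl ether | C=COCC | starting material
7 | 1-chloro-1-ethoxy-2-(phenylselanyl)ethane | CCOC(Cl)C[Se]c1ccccc1 | intermediate
8 | (phenylselanyl)acetaldehyde | O=CC[Se]c1ccccc1 | intermediate
9 | isopropenylmagnesium bromide | C=C(C)[Mg]Br | starting material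
10 | bromomagnesium C9=C10 enolate, 5β-isopropenyl, 6α-TBS-oxy | CC1=C(O[Mg]Br)CC[C@H](O[Si](C)(C)C(C)(C)C)[C@H]1C(C)=C | intermediate
11 | chlorozinc C9=C10 enolate, 5β-isopropenyl, 6α-TBS-oxy | CC1=C(O[Zn]Cl)CC[C@H](O[Si](C)(C)C(C)(C)C)[C@H]1C(C)=C | intermediate
12 | 10α-[1-hydroxy-2-(phenylselanyl)ethyl]-5β-isopropenyl-10β-methyl-6α-(TBS-oxy)cyclohexan-9-one (carbinol epimers) | OC(C[Se]c2ccccc2)[C@]1(C)C(=O)CC[C@H](O[Si](C)(C)C(C)(C)C)[C@H]1C(C)=C | intermediate
13 | 5β-isopropenyl-10β-methyl-6α-(TBS-oxy)-10α-vinylcyclohexan-9-one | C=C[C@]1(C)C(=O)CC[C@H](O[Si](C)(C)C(C)(C)C)[C@H]1C(C)=C | intermediate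
14 | 5β-isopropenyl-10β-methyl-6α-(TBS-oxy)-10α-vinylcyclohexan-9α-ol | C=C[C@]1(C)[C@H](O)CC[C@H](O[Si](C)(C)C(C)(C)C)[C@H]1C(C)=C | intermediate
15 | 5β-isopropenyl-9α-(4-methoxybenzyloxy)-10β-methyl-6α-(TBS-oxy)-10α-vinylcyclohexane | C=C[C@]1(C)[C@H](OCc2ccc(OC)cc2)CC[C@H](O[Si](C)(C)C(C)(C)C)[C@H]1C(C)=C | intermediate
16 | 5β-isopropenyl-9α-(4-methoxybenzyloxy)-10β-methyl-10α-vinylcyclohexan-6α-ol | C=C[C@]1(C)[C@H](OCc2ccc(OC)cc2)CC[C@H](O)[C@H]1C(C)=C | intermediate
17 | 5β-isopropenyl-9α-(4-methoxybenzyloxy)-10β-methyl-10α-vinylcyclohexan-6-one | C=C[C@]1(C)[C@H](OCc2ccc(OC)cc2)CCC(=O)[C@H]1C(C)=C | intermediate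
18 | C6=C7 trimethylsilyl enol ether of 17 | C=C[C@]1(C)[C@H](OCc2ccc(OC)cc2)CC=C(O[Si](C)(C)C)[C@H]1C(C)=C | intermediate
19 | 5β-isopropenyl-9α-(4-methoxybenzyloxy)-10β-methyl-10α-vinylcyclohex-7-en-6-one | C=C[C@]1(C)[C@H](OCc2ccc(OC)cc2)C=CC(=O)[C@H]1C(C)=C | intermediate
20 | 8β-(pinacolatoboryl) derivative of ketone 17 | C=C[C@]1(C)[C@H](OCc2ccc(OC)cc2)[C@@H](B3OC(C)(C)C(C)(C)O3)CC(=O)[C@H]1C(C)=C | intermediate
21 | 8β-hydroxy-5β-isopropenyl-9α-(4-methoxybenzyloxy)-10β-methyl-10α-vinylcyclohexan-6-one | C=C[C@]1(C)[C@H](OCc2ccc(OC)cc2)[C@@H](O)CC(=O)[C@H]1C(C)=C | intermediate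
22 | 8β-(2-bromo-1-ethoxyethoxy) ketone (acetal epimers) | C=C[C@]1(C)[C@H](OCc2ccc(OC)cc2)[C@@H](OC(OCC)CBr)CC(=O)[C@H]1C(C)=C | intermediate
23 | lithium C6=C7 enolate of 22 | C=C[C@]1(C)[C@H](OCc2ccc(OC)cc2)[C@@H](OC(OCC)CBr)C=C(O[Li])[C@H]1C(C)=C | intermediate
24 | C6=C7 enol isobutyrate with 8β-bromoacetal (radical precursor) | C=C[C@]1(C)[C@H](OCc2ccc(OC)cc2)[C@@H](OC(OCC)CBr)C=C(OC(=O)C(C)C)[C@H]1C(C)=C | intermediate
25 | cis-fused 2-ethoxyoxolane, 6β-isobutyrate, 9α-PMB ether (acetal epimers) | C=C[C@]1(C)[C@H](OCc3ccc(OC)cc3)[C@H]2OC(OCC)C[C@H]2[C@@H](OC(=O)C(C)C)[C@H]1C(C)=C | intermediate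
26 | lactol of 25 (anomers) | C=C[C@]1(C)[C@H](OCc3ccc(OC)cc3)[C@H]2OC(O)C[C@H]2[C@@H](OC(=O)C(C)C)[C@H]1C(C)=C | intermediate
27 | 8β,12-lactone, 6β-isobutyrate, 9α-PMB ether | C=C[C@]1(C)[C@H](OCc3ccc(OC)cc3)[C@H]2OC(=O)C[C@H]2[C@@H](OC(=O)C(C)C)[C@H]1C(C)=C | intermediate
28 | lithium enolate of lactone 27 | C=C[C@]1(C)[C@H](OCc3ccc(OC)cc3)[C@H]2OC(O[Li])=C[C@H]2[C@@H](OC(=O)C(C)C)[C@H]1C(C)=C | intermediate
29 | 11α-methyl-8β,12-lactone, 6β-isobutyrate, 9α-PMB ether | C=C[C@]1(C)[C@H](OCc3ccc(OC)cc3)[C@H]2OC(=O)[C@H](C)[C@H]2[C@@H](OC(=O)C(C)C)[C@H]1C(C)=C | intermediate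
30 | C15 allylic alcohol of 29 | C=C[C@]1(C)[C@H](OCc3ccc(OC)cc3)[C@H]2OC(=O)[C@H](C)[C@H]2[C@@H](OC(=O)C(C)C)[C@H]1C(=C)CO | intermediate
31 | 9-O-PMB ether of the target | C=C[C@]1(C)[C@H](OCc3ccc(OC)cc3)[C@H]2OC(=O)[C@H](C)[C@H]2[C@@H](OC(=O)C(C)C)[C@H]1C(=C)C=O | intermediate
32 | CNP0198892.2 | C=C[C@]1(C)[C@H](O)[C@H]2OC(=O)[C@H](C)[C@H]2[C@@H](OC(=O)C(C)C)[C@H]1C(=C)C=O | target

## Step count and least certain steps

Total: 20 steps. Longest linear sequence: 19 steps (steps 1–4 and 6–20, from 1); step 5 is a one-step side branch. The absolute configuration rests on step 1, so the enantiomeric purity of 3 is to be determined before material is carried on.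

Step 16 (key step). The C11 radical may be reduced before it cyclises, or hydrogen may be delivered to C6 with poor facial selectivity. The fallback closes the same bond by a polar route. Starting from 22, KN(SiMe3)2 in THF forms the C7 enolate, which displaces the bromide intramolecularly to give the cis-fused keto acetal F1. LiBH(s-Bu)3 then reduces the C6 ketone from the open α face to the 6β-alcohol F2, and acylation with isobutyric anhydride and DMAP returns to the route at 25.

Step 6. The hindered enolate may be quenched by proton transfer from the enolisable seleno aldehyde, or the aldolate may revert, so that the quaternary centre is not formed. The fallback separates the two bond formations. From 5 and 9, the copper-catalysed addition is run with TMSCl to give the trimethylsilyl enol ether F3. A Mukaiyama aldol addition to acetaldehyde (TiCl4, CH2Cl2, −78 °C) gives the 10α-(1-hydroxyethyl) ketone F4. Dehydration with the Burgess reagent, whose syn elimination can only use the methyl hydrogens, returns to the route at 13.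

Step 8. Hydride may attack axially to a significant extent, which would erode the facial selectivity at C9. The fallback moves the reduction to an enone and puts it under reagent control. From 13, IBX in DMSO dehydrogenates toward C8 to the cyclohex-7-en-9-one F5. Corey–Bakshi–Shibata reduction, with the oxazaborolidine enantiomer that delivers hydride to the β face, gives the 9α-allylic alcohol F6. PMB protection gives F7, Bu4NF frees the allylic 6α-alcohol F8, and MnO2 oxidation returns to the route at 19.

Step 13. The syn-axial substituent on C10 may erode the facial selectivity of the boryl copper addition, the boron ate complex may eliminate the C9 ether, or the alkoxide medium may epimerise C5. The fallback uses a small nucleophile and a reductive opening. From 19, H2O2 and NaOH in MeOH at 0 °C epoxidise the enone anti to the C9 ether to give the 7β,8β-epoxy ketone F9. SmI2 in THF/MeOH at −78 °C cleaves the Cα–O bond and returns to the route at 21.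

Step 15. The enolate may expel the C8 acetal oxygen (β-elimination), be acylated on carbon, or form at C5. The fallback avoids a metal enolate altogether. From 22, soft enolisation with TBSOTf and Et3N gives the tert-butyldimethylsilyl enol ether F10. The tin hydride cyclisation of step 16 then gives the 6β-silyl ether F11. Bu4NF gives the 6β-alcohol F2 already met above, and acylation at the acetal stage, before any lactone exists, returns to the route at 25.

Step 18. The base may also deprotonate the isobutyrate methine, which would then be methylated, or the lactone enolate may take the acyl group from O6. The fallback carries C13 through the radical step. From 21, NBS and ethyl prop-1-enyl ether give the 8β-(2-bromo-1-ethoxypropoxy) ketone F12. Enol ester formation as in step 15 gives the enol isobutyrate F13, and tin hydride cyclisation of the secondary radical gives the 11-methyl 2-ethoxyoxolane F14 as C11 epimers. Hydrolysis to the lactol F15 and perruthenate oxidation as in step 17 give 29 together with its 11β-methyl epimer F16. DBU equilibrates F16 to the more stable convex methyl lactone, and the route is rejoined at 29.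

## Further compounds

F1 | step 16 | cis-fused 2-ethoxyoxolane with C6 ketone, 9α-PMB ether | C=C[C@]1(C)[C@H](OCc3ccc(OC)cc3)[C@H]2OC(OCC)C[C@H]2C(=O)[C@H]1C(C)=C
F2 | step 16 | cis-fused 2-ethoxyoxolane with 6β-hydroxyl, 9α-PMB ether | C=C[C@]1(C)[C@H](OCc3ccc(OC)cc3)[C@H]2OC(OCC)C[C@H]2[C@@H](O)[C@H]1C(C)=C
F3 | step 6 | C9=C10 trimethylsilyl enol ether, 5β-isopropenyl, 6α-TBS-oxy | CC1=C(O[Si](C)(C)C)CC[C@H](O[Si](C)(C)C(C)(C)C)[C@H]1C(C)=C
F4 | step 6 | 10α-(1-hydroxyethyl)-5β-isopropenyl-10β-methyl-6α-(TBS-oxy)cyclohexan-9-one | CC(O)[C@]1(C)C(=O)CC[C@H](O[Si](C)(C)C(C)(C)C)[C@H]1C(C)=C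
F5 | step 8 | 5β-isopropenyl-10β-methyl-6α-(TBS-oxy)-10α-vinylcyclohex-7-en-9-one | C=C[C@]1(C)C(=O)C=C[C@H](O[Si](C)(C)C(C)(C)C)[C@H]1C(C)=C
F6 | step 8 | 5β-isopropenyl-10β-methyl-6α-(TBS-oxy)-10α-vinylcyclohex-7-en-9α-ol | C=C[C@]1(C)[C@H](O)C=C[C@H](O[Si](C)(C)C(C)(C)C)[C@H]1C(C)=C
F7 | step 8 | 9α-PMB ether of F6 | C=C[C@]1(C)[C@H](OCc2ccc(OC)cc2)C=C[C@H](O[Si](C)(C)C(C)(C)C)[C@H]1C(C)=C
F8 | step 8 | 5β-isopropenyl-9α-(4-methoxybenzyloxy)-10β-methyl-10α-vinylcyclohex-7-en-6α-ol | C=C[C@]1(C)[C@H](OCc2ccc(OC)cc2)C=C[C@H](O)[C@H]1C(C)=C
F9 | step 13 | 7β,8β-epoxy-5β-isopropenyl-9α-(4-methoxybenzyloxy)-10β-methyl-10α-vinylcyclohexan-6-one | C=C[C@]1(C)[C@H](OCc3ccc(OC)cc3)[C@H]2O[C@H]2C(=O)[C@H]1C(C)=C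
F10 | step 15 | C6=C7 tert-butyldimethylsilyl enol ether with 8β-bromoacetal | C=C[C@]1(C)[C@H](OCc2ccc(OC)cc2)[C@@H](OC(OCC)CBr)C=C(O[Si](C)(C)C(C)(C)C)[C@H]1C(C)=C
F11 | step 15 | cis-fused 2-ethoxyoxolane with 6β-TBS ether, 9α-PMB ether | C=C[C@]1(C)[C@H](OCc3ccc(OC)cc3)[C@H]2OC(OCC)C[C@H]2[C@@H](O[Si](C)(C)C(C)(C)C)[C@H]1C(C)=C
F12 | step 18 | 8β-(2-bromo-1-ethoxypropoxy) ketone | C=C[C@]1(C)[C@H](OCc2ccc(OC)cc2)[C@@H](OC(OCC)C(C)Br)CC(=O)[C@H]1C(C)=C
F13 | step 18 | C6=C7 enol isobutyrate with 8β-(2-bromo-1-ethoxypropoxy) group | C=C[C@]1(C)[C@H](OCc2ccc(OC)cc2)[C@@H](OC(OCC)C(C)Br)C=C(OC(=O)C(C)C)[C@H]1C(C)=C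
F14 | step 18 | 11-methyl cis-fused 2-ethoxyoxolane, 6β-isobutyrate (C11 and C12 epimers) | C=C[C@]1(C)[C@H](OCc3ccc(OC)cc3)[C@H]2OC(OCC)C(C)[C@H]2[C@@H](OC(=O)C(C)C)[C@H]1C(C)=C
F15 | step 18 | 11-methyl lactol (C11 and C12 epimers) | C=C[C@]1(C)[C@H](OCc3ccc(OC)cc3)[C@H]2OC(O)C(C)[C@H]2[C@@H](OC(=O)C(C)C)[C@H]1C(C)=C
F16 | step 18 | 11β-methyl-8β,12-lactone (C11 epimer of 29) | C=C[C@]1(C)[C@H](OCc3ccc(OC)cc3)[C@H]2OC(=O)[C@@H](C)[C@H]2[C@@H](OC(=O)C(C)C)[C@H]1C(C)=C
A1 | alternative 1 | cyclohexane with cis-fused relay α-methylene lactone (C15 to O6), 8-TES ether, 9-TBS ether, tert-butyl ester arm on C7 | C=C[C@]1(C)[C@H](O[Si](C)(C)C(C)(C)C)[C@@H](O[Si](CC)(CC)CC)[C@@H]([C@@H](C)C(=O)OC(C)(C)C)[C@H]2OC(=O)C(=C)[C@@H]12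
A2 | alternative 1 | open-chain C6 aldehyde with (Z)-2-(bromomethyl)enoate (methyl ester) on C10 | C=C[C@](/C=C(\CBr)C(=O)OC)(C)[C@H](O[Si](C)(C)C(C)(C)C)[C@@H](O[Si](CC)(CC)CC)[C@@H]([C@@H](C)C(=O)OC(C)(C)C)C=O
A3 | alternative 2 | cyclohexene (C8=C9) with C10 methyl and vinyl, C6 isobutyrate, methyl ester arm on C7, dioxanyl on C5 | C=C[C@]1(C)C=C[C@@H]([C@@H](C)C(=O)OC)[C@@H](OC(=O)C(C)C)[C@H]1C1COC(C)(C)OC1
A4 | alternative 2 | open-chain triene with methyl-divinyl C10 | C=C[C@@H]([C@@H](C)C(=O)OC)[C@@H](OC(=O)C(C)C)[C@H](C(C)(C=C)C=C)C1COC(C)(C)OC1
A5 | alternative 3 | cis-fused bicyclo[4.2.0]oct-7-en-2-one photoadduct | O=C1CC[C@@H](O[Si](C)(C)C(C)(C)C)[C@]2(CCOCc3ccc(OC)cc3)C=C(CO[Si](C(C)C)(C(C)C)C(C)C)[C@H]12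
A6 | alternative 3 | 3-[2-(4-methoxybenzyloxy)ethyl]-4-(TBS-oxy)cyclohex-2-enone | O=C1C=C(CCOCc2ccc(OC)cc2)[C@H](O[Si](C)(C)C(C)(C)C)CC1
A7 | alternative 3 | triisopropylsilyl propargyl ether | C#CCO[Si](C(C)C)(C(C)C)C(C)C
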